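**Plan**
1. Feature: the hydroxyls on C5 and C8 of the benzene ring are para. The ring is therefore the reduced form of a 1,4-benzoquinone whose C4a=C8a bond is an electrophilic enedione C=C, and the pyran ring (O1, C2, C3, C4, C4a, C8a) is attached at exactly these two carbons.
2. Retrosynthesis: cut C4–C4a and O1–C8a together, giving a 4a-bromoquinone and a cis HO–CMe2–CH=CH–SnBu3 unit. Then cut the two quinone C=O groups (to a para-dimethoxyarene), then C4a–Br, then the aryl–acyl bond at C6.
3. Forward: the 3-phenylpropanoyl chain is joined to 1,2,4-trimethoxybenzene by directed lithiation, and the ring is brominated and oxidized to the quinone. The pyran ring arises last, in a coupling/oxa-Michael/aromatization cascade that restores the benzene ring and both free phenols at once.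
4. Helpers: the bromine (regiochemical marker and activating group) and the quinone oxidation level are both consumed within the key step, so nothing has to be removed afterwards.
5. Stereochemistry: the target has no stereocentre. The cis C3=C4 bond comes from the (Z)-stannane, whose geometry is fixed by a cyclic alkenylalanate.

Key step: step 6

Remark: ring atoms carry 2H-chromene numbering of the target (O1, C2, C3, C4, C4a, C5 to C8, C8a) throughout, also in the precursors.

**Step 1**
Reactants: 1 3-phenylpropanoyl chloride; 2 N,O-dimethylhydroxylamine hydrochloride
Product: 3 N-methoxy-N-methyl-3-phenylpropanamide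
Conditions: K2CO3, CH2Cl2/H2O, 0 °C to rt
Reagents that add atoms: none
Why: Schotten–Baumann N-acylation of the hydroxylamine liberated by K2CO3 should give the Weinreb amide, a routine acyl substitution with no competing site.

**Step 2**
Reactants: 4 1,2,4-trimethoxybenzene; 3 N-methoxy-N-methyl-3-phenylpropanamide
Product: 6 1-(2,3,6-trimethoxyphenyl)-3-phenylpropan-1-one, via aryllithium 5 (not isolated)
Conditions: n-BuLi, THF, 0 °C to rt; then 3, −78 °C to rt; 1 M HCl
Reagents that add atoms: none
Why: Directed ortho-metalation removes the one ring proton of 4 that is flanked by two methoxy groups (future C6), and the Weinreb ketone synthesis with 3 should deliver the ketone without over-addition.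

**Step 3**
Reactants: 6 1-(2,3,6-trimethoxyphenyl)-3-phenylpropan-1-one
Product: 7 1-(3-bromo-2,5,6-trimethoxyphenyl)-3-phenylpropan-1-one
Conditions: NBS, MeCN, 0 °C to rt, dark
Reagents that add atoms: N-bromosuccinimide O=C1CCC(=O)N1Br
Why: Electrophilic aromatic bromination should go to future C4a, which is ortho to one methoxy group and para to another, whereas future C8a is activated by a single ortho methoxy group and lies para to the acyl group.

**Step 4**
Reactants: 7 1-(3-bromo-2,5,6-trimethoxyphenyl)-3-phenylpropan-1-one
Product: 8 2-bromo-5-methoxy-6-(3-phenylpropanoyl)cyclohexa-2,5-diene-1,4-dione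
Conditions: (NH4)2Ce(NO3)6 (2.5 equiv), MeCN/H2O, 0 °C, short contact time; used at once
Reagents that add atoms: water O
Why: Oxidative demethylation of the para-dimethoxy pair by tetravalent cerium (two one-electron oxidations, attack of water at the two ipso carbons, loss of methanol) should give the 1,4-quinone and leave the third methoxy group, the bromine and the side chain untouched.

**Step 5**
Reactants: 9 2-methylbut-3-yn-2-ol
Product: 11 (Z)-2-methyl-4-(tributylstannyl)but-3-en-2-ol, via cyclic alanate 10 (not isolated)
Conditions: LiAlH4, THF, 0 to 45 °C; then Bu3SnOTf, −78 to 0 °C; H2O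
Reagents that add atoms: tributyltin trifluoromethanesulfonate CCCC[Sn](CCCC)(CCCC)OS(=O)(=O)C(F)(F)F
Why: Hydroxyl-directed trans-hydroalumination of the propargylic alcohol places aluminium on the terminal carbon inside a five-membered cyclic alanate, so tin-for-aluminium exchange with retention can only give the cis (Z) γ-hydroxyvinylstannane.

**Step 6**
Reactants: 8 2-bromo-5-methoxy-6-(3-phenylpropanoyl)cyclohexa-2,5-diene-1,4-dione; 11 (Z)-2-methyl-4-(tributylstannyl)but-3-en-2-ol
Product: 14 flemistrictin D, via vinylquinone 12 (not isolated), via dienol adduct 13 (not isolated)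
Conditions: Pd2(dba)3 (cat.), AsPh3 (cat.), CuI (cat.), degassed 1,4-dioxane (0.01 M), 25 to 50 °C, argon, dark
Reagents that add atoms: none
Why: Proposed new method: zerovalent palladium inserts into the C4a–Br bond of 8 (a vinylogous acyl bromide), and Stille transmetalation with 11 followed by reductive elimination with retention gives vinylquinone 12, in which the cis C3=C4 bond and the gem-dimethyl group hold the tertiary hydroxyl next to C8a–H. The hydroxyl then adds to C8a, the β-carbon of the C5(=O)–C4a=C8a enone, closing the pyran ring in a 6-endo-trig oxa-Michael mode to dienol 13, and transfer of the C8a proton to the C8 oxygen aromatizes the carbocycle to the C5/C8 hydroquinone, so the event is redox-neutral and ends at the target. The closest known reaction types are the Stille coupling of bromoquinones with alkenylstannanes and the conjugate addition of tethered alcohols to quinones followed by enolization, and what is new is their union in one flask as an annulation that uses a hindered tertiary alcohol. No stereocentre remains, because C8a of 13 is transient and is erased on aromatization, and the only stereochemical element, the cis C3=C4 bond, is carried over from 11. The regiochemistry is secured by the substrate, since carbon can enter only at the brominated C4a and the oxygen can then reach only C8a for conjugate addition, while its addition to the C5 carbonyl is reversible and unproductive and chelation of the C5 and side-chain carbonyls by the Bu3SnBr formed should raise the electrophilicity of C8a. AsPh3 is chosen because it does not add to quinones as PPh3 does, high dilution disfavours Diels–Alder self-dimerization of 12, and hydrogen exchange between 14 and the quinones 8 and 12 is reversible and should be drained by the irreversible ring closure.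

**Compound list**
1 | 3-phenylpropanoyl chloride | O=C(Cl)CCc1ccccc1 | starting material
2 | N,O-dimethylhydroxylamine hydrochloride | CNOC.Cl | starting material
3 | N-methoxy-N-methyl-3-phenylpropanamide | CON(C)C(=O)CCc1ccccc1 | intermediate
4 | 1,2,4-trimethoxybenzene | COc1ccc(OC)c(OC)c1 | starting material
5 | (2,3,6-trimethoxyphenyl)lithium, not isolated | [Li]c1c(OC)ccc(OC)c1OC | intermediate
6 | 1-(2,3,6-trimethoxyphenyl)-3-phenylpropan-1-one | COc1ccc(OC)c(C(=O)CCc2ccccc2)c1OC | intermediate
7 | 1-(3-bromo-2,5,6-trimethoxyphenyl)-3-phenylpropan-1-one | COc1cc(Br)c(OC)c(C(=O)CCc2ccccc2)c1OC | intermediate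
8 | 2-bromo-5-methoxy-6-(3-phenylpropanoyl)cyclohexa-2,5-diene-1,4-dione | COC1=C(C(=O)CCc2ccccc2)C(=O)C(Br)=CC1=O | intermediate
9 | 2-methylbut-3-yn-2-ol | CC(C)(O)C#C | starting material
10 | lithium 2,2-dihydrido-5,5-dimethyl-2,5-dihydro-1,2-oxaaluminol-2-uide (cyclic cis-alkenylalanate), not isolated | [Li+].CC1(C)C=C[AlH2-]O1 | intermediate
11 | (Z)-2-methyl-4-(tributylstannyl)but-3-en-2-ol | CCCC[Sn](CCCC)(CCCC)/C=C\C(C)(C)O | intermediate
12 | 2-[(Z)-3-hydroxy-3-methylbut-1-en-1-yl]-5-methoxy-6-(3-phenylpropanoyl)cyclohexa-2,5-diene-1,4-dione, not isolated | COC1=C(C(=O)CCc2ccccc2)C(=O)C(/C=C\C(C)(C)O)=CC1=O | intermediate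
13 | 5-hydroxy-7-methoxy-2,2-dimethyl-6-(3-phenylpropanoyl)-2H-chromen-8(8aH)-one, racemic at the transient C8a, not isolated | COC1=C(C(=O)CCc2ccccc2)C(O)=C2C=CC(C)(C)OC2C1=O | intermediate
14 | flemistrictin D, 1-(5,8-dihydroxy-7-methoxy-2,2-dimethyl-2H-chromen-6-yl)-3-phenylpropan-1-one | COc1c(O)c2c(c(O)c1C(=O)CCc1ccccc1)C=CC(C)(C)O2 | target

**Count**
Total step count: 6.
Longest linear sequence: 5 steps (steps 1, 2, 3, 4 and 6). Step 5 is a one-step side branch.

**Steps most likely to fail**

Step 6.
- Several processes may outrun the closure:
  - hydrogen transfer between the hydroquinone product and the quinones still present;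
  - capture of zerovalent palladium by the quinone;
  - protodestannylation of 11 by the phenols that build up;
  - Diels–Alder self-dimerization of the vinylquinone;
  - a slow ring closure, because C8a is the less electrophilic end of the enedione.
- The fallback uses known chemistry and makes the two bonds in separate flasks. It sets out from 7 and 11 and comes back to the route at 14.
- A Stille coupling at the arene oxidation level (Pd(PPh3)4, CuI, DMF, 80 °C) should give (Z)-1-[3-(3-hydroxy-3-methylbut-1-en-1-yl)-2,5,6-trimethoxyphenyl]-3-phenylpropan-1-one F1.
- Excess (NH4)2Ce(NO3)6 in MeCN/H2O should then demethylate F1 oxidatively to 12, which closes as above.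
- The surplus oxidant carries all material on to 7-methoxy-2,2-dimethyl-6-(3-phenylpropanoyl)-2H-chromene-5,8-dione F2, so redox exchange can no longer divert it.
- Aqueous Na2S2O4 (EtOAc, rt) should reduce F2 to 14.

Step 4.
- Electron transfer from an arene that carries both bromine and an acyl group may be slow.
- The acidic aqueous medium may hydrolyse the vinylogous ester methoxy group of the quinone or nitrate the ring.
- The fallback sets out from 7 and comes back at 8. It separates oxidation from unmasking.
- Anodic oxidation (Pt anode, KOH, MeOH, 0 °C, undivided cell) should give the quinone bis(dimethyl ketal) 1-(5-bromo-2,3,3,6,6-pentamethoxycyclohexa-1,4-dien-1-yl)-3-phenylpropan-1-one F3.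
- Brief hydrolysis of F3 with dilute HCl in THF/H2O should release 8 under milder, oxidant-free conditions.

Step 5.
- Deprotonation of the terminal alkyne may compete with hydride delivery.
- Hydroalumination of the hindered tertiary alkynol may stay incomplete.
- The C–Al bond may be protonated before stannylation, and the cis stannane may isomerize.
- The fallback sets out from 9 and comes back at 11.
- Double deprotonation (n-BuLi, 2 equiv, THF, −78 °C) and C-stannylation with Bu3SnCl should give 2-methyl-4-(tributylstannyl)but-3-yn-2-ol F4.
- Syn-hydrozirconation with Cp2Zr(H)Cl (THF, rt) puts zirconium geminal to tin, and protonolysis with retention (H2O) should then give 11 with tin cis to the carbinol carbon.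

**Further compounds**
F1 | step 6 | (Z)-1-[3-(3-hydroxy-3-methylbut-1-en-1-yl)-2,5,6-trimethoxyphenyl]-3-phenylpropan-1-one | COc1cc(/C=C\C(C)(C)O)c(OC)c(C(=O)CCc2ccccc2)c1OC
F2 | step 6 | 7-methoxy-2,2-dimethyl-6-(3-phenylpropanoyl)-2H-chromene-5,8-dione | COC1=C(C(=O)CCc2ccccc2)C(=O)C2=C(OC(C)(C)C=C2)C1=O
F3 | step 4 | 1-(5-bromo-2,3,3,6,6-pentamethoxycyclohexa-1,4-dien-1-yl)-3-phenylpropan-1-one | COC1=C(C(=O)CCc2ccccc2)C(OC)(OC)C(Br)=CC1(OC)OC
F4 | step 5 | 2-methyl-4-(tributylstannyl)but-3-yn-2-ol | CCCC[Sn](CCCC)(CCCC)C#CC(C)(C)O
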